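## Retrosynthetic overview

1. Target 28 ⇐ 27 by a final OsO4 syn‑dihydroxylation of C11=C12; 27 ⇐ 25 by CBS reduction of the C2 ketone and acetylation.
2. 25 ⇐ 23 by one macrocyclising intramolecular Diels–Alder reaction (bonds C1–C10 and C13–C14; cyclohexene ring A and ten‑membered ring B form together), then loss of HBr to give C13=C14.
3. 23 ⇐ 21: the γ‑lactone (ring C) is closed first, by an intramolecular Reformatsky reaction (C8–C17) of a C7 2‑bromopropanoate onto the C8 ketone.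
4. 21 ⇐ enal 8 + dienone 14: boron aldol (C7–C8), Felkin reduction (C9), two acylations, double oxidation.
5. 8 ⇐ neryl acetate (supplies the 5Z alkene); 14 ⇐ 3‑methyl‑3‑sulfolene + methyl glycolate. Ring order: C, then A and B in one operation.

Convention: locants C1–C20 are briarane locants of the target (ring A: C1, C10–C14; ring B: C1–C10; lactone: O–C7, C8, C17, C19=O; methyls C15 on C1, C16 on C5, C18 on C17, C20 on C11). C2 is a 1:1 epimer mixture from step 2 until step 14 oxidises it, and the CHBr centre of the 2‑bromopropanoate (steps 10–14) is also a mixture; both are left undefined in the SMILES.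

Assumption: (+)‑Ipc2BOTf is taken as the antipode that sends the enol borinate to the Re face of aldehyde 8 (7S); if the sense is reversed, (–)‑Ipc2BOTf is used and nothing else changes.

## Route

Step 1
Reactants: 1 neryl acetate [(2Z)-3,7-dimethylocta-2,6-dien-1-yl acetate]
Product: 3 (2Z)-3-methyl-6-oxohex-2-en-1-yl acetate, via secondary ozonide 2 (not isolated)
Conditions: O3 (1.0 equiv), CH2Cl2/pyridine, −78 °C; Me2S
Reagents that add atoms: ozone, [O-][O+]=O
Why: Site‑selective ozonolysis with reductive work‑up: the distal trisubstituted alkene is far more electron‑rich than the acetate‑deactivated allylic one, so the 5Z alkene survives.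

Step 2
Reactants: 3 (2Z)-3-methyl-6-oxohex-2-en-1-yl acetate
Product: 4 (2Z)-6-hydroxy-3-methyloct-2-en-7-yn-1-yl acetate (racemic)
Conditions: HC≡CMgBr (1.2 equiv), THF, −78 °C
Reagents that add atoms: ethynylmagnesium bromide, C#C[Mg]Br
Why: Grignard 1,2‑addition to the aldehyde is much faster than attack on the acetate at −78 °C; the new carbinol (C2) is racemic and is oxidised later.

Step 3
Reactants: 4 (2Z)-6-hydroxy-3-methyloct-2-en-7-yn-1-yl acetate
Product: 6 (2Z,7Z)-8-bromo-3,7-dimethylocta-2,7-diene-1,6-diol (racemic), via alkenylmagnesium bis-alkoxide 5 (not isolated)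
Conditions: MeMgBr (5 equiv), CuI (20 mol %), Et2O, 0 °C → rt; NBS, −78 → 0 °C
Reagents that add atoms: methylmagnesium bromide, C[Mg]Br; N-bromosuccinimide, O=C1CCC(=O)N1Br
Why: Duboudin copper‑catalysed anti‑carbomagnesiation of the propargylic alkoxide puts methyl on the proximal carbon and magnesium on the terminal carbon cis to the carbinol, NBS brominates the alkenyl Grignard with retention, and excess MeMgBr removes the acetate.

Step 4
Reactants: 6 (2Z,7Z)-8-bromo-3,7-dimethylocta-2,7-diene-1,6-diol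
Product: 7 (2Z,7Z)-8-bromo-6-hydroxy-3,7-dimethylocta-2,7-dienal (racemic)
Conditions: TEMPO (10 mol %), PhI(OAc)2, CH2Cl2, rt
Reagents that add atoms: none
Why: TEMPO/PhI(OAc)2 oxidation is selective for the primary allylic alcohol over the hindered secondary one and does not isomerise the Z‑enal.

Step 5
Reactants: 7 (2Z,7Z)-8-bromo-6-hydroxy-3,7-dimethylocta-2,7-dienal
Product: 8 (2Z,7Z)-8-bromo-6-[(tert-butyldimethylsilyl)oxy]-3,7-dimethylocta-2,7-dienal (racemic)
Conditions: TBSCl, imidazole, DMF, 0 °C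
Reagents that add atoms: tert-butyldimethylsilyl chloride, CC(C)(C)[Si](C)(C)Cl
Why: Standard silyl ether formation masks C2–OH through the acylation and reduction steps that follow.

Step 6
Reactants: 9 methyl glycolate
Product: 10 methyl 2-[(tert-butyldimethylsilyl)oxy]acetate
Conditions: TBSCl, imidazole, CH2Cl2, rt
Reagents that add atoms: tert-butyldimethylsilyl chloride, CC(C)(C)[Si](C)(C)Cl
Why: Standard silylation; the bulky, non‑chelating TBS ether later enforces Felkin control at C9.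

Step 7
Reactants: 11 3-methyl-3-sulfolene (3-methyl-2,5-dihydrothiophene 1,1-dioxide), 10 methyl 2-[(tert-butyldimethylsilyl)oxy]acetate
Product: 13 2-{[(tert-butyldimethylsilyl)oxy]acetyl}-3-methyl-2,5-dihydrothiophene 1,1-dioxide (racemic), via 2-lithio-3-methyl-3-sulfolene 12 (not isolated)
Conditions: LiHMDS (2.2 equiv), THF, −78 °C; then 10; aq NH4Cl
Reagents that add atoms: none
Why: Claisen‑type C‑acylation of the sulfonyl‑stabilised allyl anion, which forms at C2 (the terminus not carrying the methyl); the second equivalent of base holds the β‑keto sulfone as its enolate.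

Step 8
Reactants: 13 2-{[(tert-butyldimethylsilyl)oxy]acetyl}-3-methyl-2,5-dihydrothiophene 1,1-dioxide
Product: 14 (3E)-1-[(tert-butyldimethylsilyl)oxy]-4-methylhexa-3,5-dien-2-one
Conditions: PhMe, NaHCO3, 110 °C
Reagents that add atoms: none
Why: Cheletropic extrusion of SO2 from the 2‑substituted 3‑sulfolene is disrotatory with the acyl group turning outward, which gives the E‑diene.

Step 9
Reactants: 14 (3E)-1-[(tert-butyldimethylsilyl)oxy]-4-methylhexa-3,5-dien-2-one, 8 (2Z,7Z)-8-bromo-6-[(tert-butyldimethylsilyl)oxy]-3,7-dimethylocta-2,7-dienal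
Product: 16 (3E,6R,7S,8Z,13Z)-14-bromo-6,12-bis[(tert-butyldimethylsilyl)oxy]-7-hydroxy-3,9,13-trimethyltetradeca-1,3,8,13-tetraen-5-one (briarane 7S,8R), via (Z)-enol diisopinocampheylborinate 15 (not isolated)
Conditions: (+)-Ipc2BOTf, i-Pr2NEt, CH2Cl2, −78 °C; then 8, −78 → −20 °C; H2O2, MeOH, pH 7 buffer
Reagents that add atoms: none
Why: Paterson boron aldol: the (Z)-enol borinate (OTBS cis to OB) reacts through a Zimmerman–Traxler chair to give the 7,8‑syn adduct, and the Ipc ligands select the aldehyde Re face (7S).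

Step 10
Reactants: 16 syn‑aldol adduct (briarane 7S,8R)
Product: 17 (3E,6R,7S,8Z,13Z)-14-bromo-6,12-bis[(tert-butyldimethylsilyl)oxy]-3,9,13-trimethyl-5-oxotetradeca-1,3,8,13-tetraen-7-yl 2-bromopropanoate
Conditions: 2-bromopropanoyl bromide, pyridine, CH2Cl2, −20 °C
Reagents that add atoms: 2-bromopropanoyl bromide, CC(Br)C(Br)=O
Why: O‑acylation under mild base puts the future lactone carbons (C17, C18, C19) on O7 before O9 exists, which is what differentiates the two oxygens flanking C8.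

Step 11
Reactants: 17 C7 2-bromopropanoate, C9 ketone
Product: 18 (3E,5R,6S,7S,8Z,13Z)-14-bromo-6,12-bis[(tert-butyldimethylsilyl)oxy]-5-hydroxy-3,9,13-trimethyltetradeca-1,3,8,13-tetraen-7-yl 2-bromopropanoate (briarane 9R)
Conditions: NaBH4, CeCl3·7H2O, MeOH/THF, −78 °C
Reagents that add atoms: none
Why: Luche 1,2‑reduction of the dienyl ketone under Felkin–Anh control (hydride anti to the α‑OTBS bond) gives the 8,9‑syn alcohol, hence the 7,9‑syn array; esters and the alkenyl bromide are untouched at −78 °C.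

Step 12
Reactants: 18 C9 alcohol
Product: 19 (3E,5R,6S,7S,8Z,13Z)-5-(acetyloxy)-14-bromo-6,12-bis[(tert-butyldimethylsilyl)oxy]-3,9,13-trimethyltetradeca-1,3,8,13-tetraen-7-yl 2-bromopropanoate
Conditions: Ac2O, pyridine, DMAP (cat.), CH2Cl2, 0 °C
Reagents that add atoms: acetic anhydride, CC(=O)OC(C)=O
Why: Standard acetylation installs the final C9 acetate.

Step 13
Reactants: 19 C9 acetate, bis‑TBS ether
Product: 20 (3E,5R,6S,7S,8Z,13Z)-5-(acetyloxy)-14-bromo-6,12-dihydroxy-3,9,13-trimethyltetradeca-1,3,8,13-tetraen-7-yl 2-bromopropanoate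
Conditions: HF·pyridine, pyridine/THF, 0 °C → rt
Reagents that add atoms: none
Why: Buffered fluoride cleaves both secondary TBS ethers (O8 and O2) without acyl migration or loss of the esters.

Step 14
Reactants: 20 C8,C2‑diol
Product: 21 (3E,5R,7S,8Z,13Z)-5-(acetyloxy)-14-bromo-3,9,13-trimethyl-6,12-dioxotetradeca-1,3,8,13-tetraen-7-yl 2-bromopropanoate
Conditions: Dess–Martin periodinane (3 equiv), NaHCO3, CH2Cl2, 0 °C → rt
Reagents that add atoms: none
Why: Dess–Martin oxidation of both secondary alcohols gives the C8 ketone and the β‑bromo enone dienophile under non‑basic conditions, so C7 and C9 do not epimerise.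

Step 15
Reactants: 21 C8 ketone, C7 2-bromopropanoate
Product: 23 (1R,2E)-1-{(2S,3R,4R)-2-[(1Z,6Z)-7-bromo-2,6-dimethyl-5-oxohepta-1,6-dien-1-yl]-3-hydroxy-4-methyl-5-oxooxolan-3-yl}-3-methylpenta-2,4-dien-1-yl acetate (briarane 7S,9R,17R; C8 as in the target), via zinc ester enolate 22 (not isolated)
Conditions: activated Zn dust (TMSCl), THF, 0 °C → rt; aq NH4Cl
Reagents that add atoms: none
Why: Intramolecular Reformatsky reaction (the classical closure of cardenolide butenolide precursors): zinc inserts only into the α‑bromo ester, the enolate closes the five‑membered ring on C8 with the large C9 substituent trans to the C7 side chain, and the reversible zinc aldolate settles with Me‑18 trans to C9 (cis to OH).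

Step 16
Reactants: 23 lactone‑tethered diene/β‑bromo enone
Product: 25 (1S,5Z,7S,8S,9R,10S,17R)-9-acetoxy-8-hydroxy-2-oxobriara-5,11,13-trien-19,7-olide, via bromo cycloadduct 24 (not isolated)
Conditions: PhMe (1 mM), BHT, 150 °C, sealed tube; then DBU, 40 °C
Reagents that add atoms: none
Why: Proposed new method: a macrocyclising intramolecular Diels–Alder reaction (closest known type: the Diels–Alder closures that form the cyclohexene and the carbocyclic macro‑ring of cytochalasans, plus β‑halo‑enone cycloaddition/dehydrohalogenation) in which the lactone and the 5Z alkene pre‑organise the eight‑atom tether, A(1,3) strain with Me‑20 puts H9 in the diene plane so the dienophile arrives on the C8 face anti to the C9 acetate (10S), the α‑methyl enone reacts carbonyl‑exo to give the trans ring fusion (1S), and E2 loss of HBr can only occur toward C13.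

Step 17
Reactants: 25 C2 ketone
Product: 26 (1S,2R,5Z,7S,8S,9R,10S,17R)-9-acetoxy-2,8-dihydroxybriara-5,11,13-trien-19,7-olide
Conditions: (S)-Me-CBS (0.5 equiv), catecholborane (3 equiv), PhMe, −60 °C
Reagents that add atoms: none
Why: Corey–Bakshi–Shibata reduction: with quaternary C1 as the large group and C3H2 as the small group the (S)-catalyst gives the 2R alcohol, and catecholborane at −60 °C spares the lactone, the acetate and the diene.

Step 18
Reactants: 26 C2 alcohol
Product: 27 (1S,2R,5Z,7S,8S,9R,10S,17R)-2,9-diacetoxy-8-hydroxybriara-5,11,13-trien-19,7-olide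
Conditions: Ac2O, Et3N, DMAP (cat.), CH2Cl2, 0 °C → rt
Reagents that add atoms: acetic anhydride, CC(=O)OC(C)=O
Why: Acetylation of the secondary C2 alcohol; the tertiary, hydrogen‑bonded C8–OH is too hindered to react under these conditions.

Step 19
Reactants: 27 ring‑A diene diacetate
Product: 28 (1S,2R,5Z,7S,8S,9R,10S,11S,12R,17R)-2,9-diacetoxy-8,11,12-trihydroxybriara-5,13-dien-19,7-olide (CNP0146024.1)
Conditions: OsO4 (5 mol %), NMO, acetone/H2O, 0 °C; aq Na2SO3
Reagents that add atoms: osmium tetroxide, O=[Os](=O)(=O)=O; N-methylmorpholine N-oxide, C[N+]1([O-])CCOCC1; water, O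
Why: Upjohn syn‑dihydroxylation: OsO4 takes the more electron‑rich trisubstituted C11=C12 bond of the conjugated diene from the face anti to C9 (on C10) and to Me‑15, giving the 11S,12R cis‑diol, while C5=C6 is deactivated by the allylic lactone oxygen and shielded inside the ten‑membered ring.

## Compound list

1 | neryl acetate, (2Z)-3,7-dimethylocta-2,6-dien-1-yl acetate | CC(=O)OC/C=C(C)\CCC=C(C)C | starting material
2 | secondary ozonide of 1 at the distal alkene | CC(=O)OC/C=C(C)\CCC1OOC(C)(C)O1 | intermediate (not isolated)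
3 | (2Z)-3-methyl-6-oxohex-2-en-1-yl acetate | CC(=O)OC/C=C(C)\CCC=O | intermediate
4 | (2Z)-6-hydroxy-3-methyloct-2-en-7-yn-1-yl acetate (racemic) | CC(=O)OC/C=C(C)\CCC(O)C#C | intermediate
5 | C8‑magnesiated (2Z)-3,7-dimethylocta-2,7-diene-1,6-diolate, Mg cis to C6, bromomagnesium salts | Br[Mg]/C=C(/C)C(O[Mg]Br)CC/C(C)=C\CO[Mg]Br | intermediate (not isolated)
6 | (2Z,7Z)-8-bromo-3,7-dimethylocta-2,7-diene-1,6-diol (racemic) | OC/C=C(C)\CCC(O)/C(C)=C\Br | intermediate
7 | (2Z,7Z)-8-bromo-6-hydroxy-3,7-dimethylocta-2,7-dienal (racemic) | O=C/C=C(C)\CCC(O)/C(C)=C\Br | intermediate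
8 | (2Z,7Z)-8-bromo-6-[(tert-butyldimethylsilyl)oxy]-3,7-dimethylocta-2,7-dienal (racemic) | O=C/C=C(C)\CCC(O[Si](C)(C)C(C)(C)C)/C(C)=C\Br | intermediate
9 | methyl glycolate | COC(=O)CO | starting material
10 | methyl 2-[(tert-butyldimethylsilyl)oxy]acetate | COC(=O)CO[Si](C)(C)C(C)(C)C | intermediate
11 | 3-methyl-3-sulfolene (3-methyl-2,5-dihydrothiophene 1,1-dioxide) | CC1=CCS(=O)(=O)C1 | starting material
12 | 2-lithio-3-methyl-2,5-dihydrothiophene 1,1-dioxide | [Li]C1C(C)=CCS1(=O)=O | intermediate (not isolated)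
13 | 2-{[(tert-butyldimethylsilyl)oxy]acetyl}-3-methyl-2,5-dihydrothiophene 1,1-dioxide (racemic) | CC1=CCS(=O)(=O)C1C(=O)CO[Si](C)(C)C(C)(C)C | intermediate
14 | (3E)-1-[(tert-butyldimethylsilyl)oxy]-4-methylhexa-3,5-dien-2-one | C=C/C(C)=C/C(=O)CO[Si](C)(C)C(C)(C)C | intermediate
15 | (Z)-enol diisopinocampheylborinate of 14 (Ipc from (–)-α-pinene) | C=C/C(C)=C/C(OB([C@@H]1[C@@H](C)[C@@H]2C[C@H](C1)C2(C)C)[C@@H]1[C@@H](C)[C@@H]2C[C@H](C1)C2(C)C)=C/O[Si](C)(C)C(C)(C)C | intermediate (not isolated)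
16 | (3E,6R,7S,8Z,13Z)-14-bromo-6,12-bis[(tert-butyldimethylsilyl)oxy]-7-hydroxy-3,9,13-trimethyltetradeca-1,3,8,13-tetraen-5-one (C12 epimers) | C=C/C(C)=C/C(=O)[C@H](O[Si](C)(C)C(C)(C)C)[C@@H](O)/C=C(C)\CCC(O[Si](C)(C)C(C)(C)C)/C(C)=C\Br | intermediate
17 | (3E,6R,7S,8Z,13Z)-14-bromo-6,12-bis[(tert-butyldimethylsilyl)oxy]-3,9,13-trimethyl-5-oxotetradeca-1,3,8,13-tetraen-7-yl 2-bromopropanoate | C=C/C(C)=C/C(=O)[C@H](O[Si](C)(C)C(C)(C)C)[C@@H](OC(=O)C(C)Br)/C=C(C)\CCC(O[Si](C)(C)C(C)(C)C)/C(C)=C\Br | intermediate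
18 | (3E,5R,6S,7S,8Z,13Z)-14-bromo-6,12-bis[(tert-butyldimethylsilyl)oxy]-5-hydroxy-3,9,13-trimethyltetradeca-1,3,8,13-tetraen-7-yl 2-bromopropanoate | C=C/C(C)=C/[C@@H](O)[C@H](O[Si](C)(C)C(C)(C)C)[C@@H](OC(=O)C(C)Br)/C=C(C)\CCC(O[Si](C)(C)C(C)(C)C)/C(C)=C\Br | intermediate
19 | (3E,5R,6S,7S,8Z,13Z)-5-(acetyloxy)-14-bromo-6,12-bis[(tert-butyldimethylsilyl)oxy]-3,9,13-trimethyltetradeca-1,3,8,13-tetraen-7-yl 2-bromopropanoate | C=C/C(C)=C/[C@@H](OC(C)=O)[C@H](O[Si](C)(C)C(C)(C)C)[C@@H](OC(=O)C(C)Br)/C=C(C)\CCC(O[Si](C)(C)C(C)(C)C)/C(C)=C\Br | intermediate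
20 | (3E,5R,6S,7S,8Z,13Z)-5-(acetyloxy)-14-bromo-6,12-dihydroxy-3,9,13-trimethyltetradeca-1,3,8,13-tetraen-7-yl 2-bromopropanoate | C=C/C(C)=C/[C@@H](OC(C)=O)[C@H](O)[C@@H](OC(=O)C(C)Br)/C=C(C)\CCC(O)/C(C)=C\Br | intermediate
21 | (3E,5R,7S,8Z,13Z)-5-(acetyloxy)-14-bromo-3,9,13-trimethyl-6,12-dioxotetradeca-1,3,8,13-tetraen-7-yl 2-bromopropanoate | C=C/C(C)=C/[C@@H](OC(C)=O)C(=O)[C@@H](OC(=O)C(C)Br)/C=C(C)\CCC(=O)/C(C)=C\Br | intermediate
22 | bromozinc ester enolate of 21 (O‑bound, at the propanoate) | C=C/C(C)=C/[C@@H](OC(C)=O)C(=O)[C@@H](OC(O[Zn]Br)=CC)/C=C(C)\CCC(=O)/C(C)=C\Br | intermediate (not isolated)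
23 | (1R,2E)-1-{(2S,3R,4R)-2-[(1Z,6Z)-7-bromo-2,6-dimethyl-5-oxohepta-1,6-dien-1-yl]-3-hydroxy-4-methyl-5-oxooxolan-3-yl}-3-methylpenta-2,4-dien-1-yl acetate | CC(=O)O[C@@H]([C@]1(O)[C@@H](C)C(=O)O[C@H]1/C=C(C)\CCC(=O)/C(C)=C\Br)/C=C(C)/C=C | intermediate
24 | (1S,5Z,7S,8S,9R,10S,14S,17R)-9-acetoxy-14-bromo-8-hydroxy-2-oxobriara-5,11-dien-19,7-olide | CC(=O)O[C@@H]1[C@H]2C(C)=CC[C@H](Br)[C@]2(C)C(=O)CC/C(C)=C\[C@@H]2OC(=O)[C@H](C)[C@]21O | intermediate (not isolated)
25 | (1S,5Z,7S,8S,9R,10S,17R)-9-acetoxy-8-hydroxy-2-oxobriara-5,11,13-trien-19,7-olide | CC(=O)O[C@@H]1[C@H]2C(C)=CC=C[C@]2(C)C(=O)CC/C(C)=C\[C@@H]2OC(=O)[C@H](C)[C@]21O | intermediate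
26 | (1S,2R,5Z,7S,8S,9R,10S,17R)-9-acetoxy-2,8-dihydroxybriara-5,11,13-trien-19,7-olide | CC(=O)O[C@@H]1[C@H]2C(C)=CC=C[C@]2(C)[C@H](O)CC/C(C)=C\[C@@H]2OC(=O)[C@H](C)[C@]21O | intermediate
27 | (1S,2R,5Z,7S,8S,9R,10S,17R)-2,9-diacetoxy-8-hydroxybriara-5,11,13-trien-19,7-olide | CC(=O)O[C@@H]1[C@H]2C(C)=CC=C[C@]2(C)[C@H](OC(C)=O)CC/C(C)=C\[C@@H]2OC(=O)[C@H](C)[C@]21O | intermediate
28 | (1S,2R,5Z,7S,8S,9R,10S,11S,12R,17R)-2,9-diacetoxy-8,11,12-trihydroxybriara-5,13-dien-19,7-olide (CNP0146024.1) | CC(=O)O[C@@H]1[C@H]2[C@](C)(O)[C@H](O)C=C[C@]2(C)[C@H](OC(C)=O)CC/C(C)=C\[C@@H]2OC(=O)[C@H](C)[C@]21O | target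

## Step count and risks

Total step count: 19. Longest linear sequence: 16 steps (steps 1–5, then 9–19); steps 6–8 are a three‑step side branch.

Steps most likely to fail:

Step 16 (macrocyclising Diels–Alder). The ten‑membered ring, the trisubstituted dienophile and the required exo/facial sense are all demanding. The fallback changes the dienophile to a sulfinyl‑activated one that eliminates by itself. It sets out from 23: thiophenol and Et3N (addition–elimination at the β‑bromo enone) give the 14‑(phenylthio) enone F1. mCPBA (1.0 equiv, −78 °C) oxidises sulfur only and gives the 14‑(phenylsulfinyl) enone F2, a doubly activated dienophile. Heating F2 (PhMe, 110 °C, 1 mM) gives the sulfinyl cycloadduct F3 (not isolated), which loses benzenesulfenic acid by thermal syn‑elimination toward C13 and comes back to the route at 25.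

Step 9 (reagent‑controlled boron aldol). Enantio‑ and syn‑selectivity with an α‑silyloxy dienyl ketone may be only moderate. The fallback uses auxiliary control and builds the dienone afterwards. It sets out from 8: an Evans syn‑glycolate aldol with (R)-4-benzyl-3-{[(tert-butyldimethylsilyl)oxy]acetyl}oxazolidin-2-one (Bu2BOTf, Et3N) gives the imide F4. Me(MeO)NH·HCl/AlMe3 gives the Weinreb amide F5. Excess 2‑lithio‑3‑methyl‑3‑sulfolene 12 gives the β‑keto sulfone F6. Thermolysis (PhMe, 110 °C, loss of SO2) comes back to the route at 16.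

Step 15 (Reformatsky lactonisation). Ketone 21 is sensitive and the C17 configuration rests on aldolate equilibration. The fallback is a copper hydride reductive aldol cyclisation. It sets out from 21: DBU (1 equiv, 0 °C) eliminates HBr from the 2‑bromopropanoate and gives the C7 acrylate F7. Cu(OAc)2·H2O/bisphosphine with tetramethyldisiloxane (−40 °C) reduces the unhindered acrylate first, and the copper enolate closes onto the C8 ketone, coming back to the route at 23.

Further compounds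
F1 | step 16 | 14-(phenylthio) analogue of 23 (β-phenylthio enone) | CC(=O)O[C@@H]([C@]1(O)[C@@H](C)C(=O)O[C@H]1/C=C(C)\CCC(=O)/C(C)=C\Sc1ccccc1)/C=C(C)/C=C
F2 | step 16 | 14-(phenylsulfinyl) analogue of 23 (sulfur epimers) | CC(=O)O[C@@H]([C@]1(O)[C@@H](C)C(=O)O[C@H]1/C=C(C)\CCC(=O)/C(C)=C\S(=O)c1ccccc1)/C=C(C)/C=C
F3 | step 16 | 14-(phenylsulfinyl) cycloadduct, sulfinyl analogue of 24 | CC(=O)O[C@@H]1[C@H]2C(C)=CC[C@H](S(=O)c3ccccc3)[C@]2(C)C(=O)CC/C(C)=C\[C@@H]2OC(=O)[C@H](C)[C@]21O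
F4 | step 9 | (R)-4-benzyl-3-[(2R,3S,4Z,9Z)-10-bromo-2,8-bis[(tert-butyldimethylsilyl)oxy]-3-hydroxy-5,9-dimethyldeca-4,9-dienoyl]oxazolidin-2-one | O=C1OC[C@@H](Cc2ccccc2)N1C(=O)[C@H](O[Si](C)(C)C(C)(C)C)[C@@H](O)/C=C(C)\CCC(O[Si](C)(C)C(C)(C)C)/C(C)=C\Br
F5 | step 9 | (2R,3S,4Z,9Z)-10-bromo-2,8-bis[(tert-butyldimethylsilyl)oxy]-3-hydroxy-N-methoxy-N,5,9-trimethyldeca-4,9-dienamide | CON(C)C(=O)[C@H](O[Si](C)(C)C(C)(C)C)[C@@H](O)/C=C(C)\CCC(O[Si](C)(C)C(C)(C)C)/C(C)=C\Br
F6 | step 9 | 2-acyl-3-methyl-3-sulfolene bearing the (2R,3S) acyl chain of F5 (β-keto sulfone) | CC1=CCS(=O)(=O)C1C(=O)[C@H](O[Si](C)(C)C(C)(C)C)[C@@H](O)/C=C(C)\CCC(O[Si](C)(C)C(C)(C)C)/C(C)=C\Br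
F7 | step 15 | C7 acrylate analogue of 21 | C=C/C(C)=C/[C@@H](OC(C)=O)C(=O)[C@@H](OC(=O)C=C)/C=C(C)\CCC(=O)/C(C)=C\Br
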